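**Plan**

1. Locants follow the naphthalene-1,7-dione numbering of the target (C1 enone carbonyl, C2 enol carbon, C3, C4 quaternary, C4a=C8a, C5, C6, C7 ketone, C8 quaternary). The diosphenol is the enol of a C1/C2 dione, so C2 is carried as a silyl ether. The C8 acetoxymethyl group is cut back to a C7 silyl enol ether and C4a=C8a to a saturated ring fusion. C5–C6 and C4a–C8a are then cut together by a retro-[4+2].
2. Enabling feature: in ring A the ketone C7 lies between C6 and the quaternary C8, so without its CH2OAc group C6=C7(OSi)–C8(Me)=C8a is a 2-siloxydiene. C4a–C5 is then a vinyl group on the quaternary C4, and C1–C4 of ring B is a four-atom tether.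
3. Forward order: a C10 diol from hexa-1,5-diyne; Ireland–Claisen rearrangement (C3–C4 bond, C4 with its vinyl group); 2,3-dimethylfuran added at C2 as a masked C1/C8a/C8/C7 enedione; oxidative opening and enol silylation; intramolecular Diels–Alder reaction closing ring B (tether) and ring A (cyclohexene) at once; dehydrogenation, hydroxymethylation at C8, acetate, diosphenol.
4. Stereochemistry: C4 comes from the reagent-controlled Ireland–Claisen step (chiral boron ketene acetal). C8 comes from a catalyst-controlled hydroxymethylation of the planarised dienol ether. C2, C3, C4a and C8a are temporary and end as sp2 carbons; the side-chain E alkene comes from syn-carboalumination.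

Key step: step 10

Assumption: in step 4 the sense of induction of the (R,R)-controller and the ketene acetal geometry are taken from the behaviour of simple substrates; only C4 must be right there, and the antipodal controller would be used if the sense proved opposite. In step 12, where C8 must be right, the ligand enantiomer that furnishes 23 is the one used.

Abbreviations: TBS = tert-butyldimethylsilyl, TBDPS = tert-butyldiphenylsilyl, TBSO/TBDPSO = the corresponding silyloxy groups, DMP = Dess–Martin periodinane.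

**Route**

Step 1
Reactants: 1 hexa-1,5-diyne
Product: 3 (2E,6E)-3,6-dimethylocta-2,6-diene-1,8-diol, via bis(dimethylalumanyl)diene 2 (not isolated)
Conditions: Me3Al, Cp2ZrCl2 (cat.), CH2Cl2, 23 °C; n-BuLi, THF, −78 → 0 °C; (CH2O)n, 23 °C; aq. HCl
Reagents that add atoms: trimethylaluminium C[Al](C)C; paraformaldehyde (as formaldehyde) C=O
Why: Zirconium-catalysed carboalumination (Negishi carboalumination) adds Me–Al syn across each terminal alkyne with aluminium on the terminal carbon, and the alkenylalanate is hydroxymethylated with retention, so both trisubstituted alkenes should form as the E isomers.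

Step 2
Reactants: 3 (2E,6E)-3,6-dimethylocta-2,6-diene-1,8-diol
Product: 4 (2E,6E)-8-(TBDPSO)-3,6-dimethylocta-2,6-dien-1-ol
Conditions: NaH (1.0 equiv), THF, 0 → 23 °C; TBDPSCl (1.0 equiv)
Reagents that add atoms: tert-butyl(chloro)diphenylsilane CC(C)(C)[Si](Cl)(c1ccccc1)c1ccccc1
Why: O-Silylation of a symmetrical diol through its sparingly soluble monosodium alkoxide should differentiate the two ends, and no stereocentre is formed.

Step 3
Reactants: 4 (2E,6E)-8-(TBDPSO)-3,6-dimethylocta-2,6-dien-1-ol; 5 propanoyl chloride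
Product: 6 (2E,6E)-8-(TBDPSO)-3,6-dimethylocta-2,6-dien-1-yl propanoate
Conditions: pyridine, DMAP (cat.), CH2Cl2, 0 °C
Reagents that add atoms: none
Why: Standard O-acylation of the primary allylic alcohol gives the allyl propanoate needed for the ester-enolate Claisen rearrangement.

Step 4
Reactants: 6 (2E,6E)-8-(TBDPSO)-3,6-dimethylocta-2,6-dien-1-yl propanoate
Product: 9 (2R,3S,6E)-8-(TBDPSO)-3-ethenyl-2,3,6-trimethyloct-6-enoic acid, via boron ketene acetal 7 (not isolated), via acyloxyborane 8 (not isolated)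
Conditions: (R,R)-2-bromo-1,3-bis{[3,5-bis(trifluoromethyl)phenyl]sulfonyl}-4,5-diphenyl-1,3,2-diazaborolidine (1.3 equiv), i-Pr2NEt, CH2Cl2, −78 → 23 °C; H2O
Reagents that add atoms: none
Why: Enantioselective Ireland–Claisen rearrangement through a chiral boron ketene acetal: soft enolisation gives 7 with the methyl cis to O–B, and the chair transition state (allylic methyl axial, chain equatorial, as fixed by the E alkene) forms the C3–C4 bond on the enolate face left open by the (R,R)-diazaborolidine, which sets the quaternary C4 (3S in 9) together with the temporary C3 centre.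

Step 5
Reactants: 9 (2R,3S,6E)-8-(TBDPSO)-3-ethenyl-2,3,6-trimethyloct-6-enoic acid
Product: 10 (2R,3S,6E)-8-(TBDPSO)-3-ethenyl-2,3,6-trimethyloct-6-en-1-ol
Conditions: LiAlH4, THF, 0 → 23 °C
Reagents that add atoms: none
Why: Hydride reduction of the carboxylic acid to the primary alcohol should leave the silyl ether, both alkenes and both stereocentres untouched.

Step 6
Reactants: 10 (2R,3S,6E)-8-(TBDPSO)-3-ethenyl-2,3,6-trimethyloct-6-en-1-ol
Product: 11 (2R,3S,6E)-8-(TBDPSO)-3-ethenyl-2,3,6-trimethyloct-6-enal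
Conditions: DMP, pyridine, CH2Cl2, 0 → 23 °C
Reagents that add atoms: none
Why: Dess–Martin oxidation under buffered, non-basic conditions should give the α-branched aldehyde without epimerisation at C3 or over-oxidation.

Step 7
Reactants: 11 (2R,3S,6E)-8-(TBDPSO)-3-ethenyl-2,3,6-trimethyloct-6-enal; 12 2,3-dimethylfuran
Product: 15 2-[(1S,2R,3S,6E)-1-(TBSO)-8-(TBDPSO)-3-ethenyl-2,3,6-trimethyloct-6-en-1-yl]-4,5-dimethylfuran, via 5-lithio-2,3-dimethylfuran 13 (not isolated), via lithium alkoxide 14 (not isolated)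
Conditions: 12, n-BuLi, THF, 0 °C; 11, −78 °C; TBSOTf, −78 → 0 °C
Reagents that add atoms: tert-butyldimethylsilyl trifluoromethanesulfonate CC(C)(C)[Si](C)(C)OS(=O)(=O)C(F)(F)F
Why: 1,2-Addition of an α-lithiofuran to the aldehyde anti to the bulky quaternary substituent (polar 1,2-induction model) should give mainly the 1S alkoxide, which is silylated in the flask; this C2 centre is temporary, so its epimer converges in step 15.

Step 8
Reactants: 15 2-[(1S,2R,3S,6E)-1-(TBSO)-8-(TBDPSO)-3-ethenyl-2,3,6-trimethyloct-6-en-1-yl]-4,5-dimethylfuran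
Product: 17 (3E,6S,7R,8S,11E)-6-(TBSO)-13-(TBDPSO)-8-ethenyl-3,7,8,11-tetramethyltrideca-3,11-diene-2,5-dione, via (Z)-enedione 16 (not isolated)
Conditions: NBS, pyridine, THF–acetone–H2O, −20 → 23 °C
Reagents that add atoms: water O
Why: Oxidative furan ring opening (bromination–hydrolysis of a 2,5-dialkylfuran to the ene-1,4-dione) should be selective because the trialkylfuran reacts far faster with NBS than the vinyl or trisubstituted alkene, and pyridine isomerises the first-formed Z enedione to the more stable E isomer, which places the tether on the outside of the future diene.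

Step 9
Reactants: 17 (3E,6S,7R,8S,11E)-6-(TBSO)-13-(TBDPSO)-8-ethenyl-3,7,8,11-tetramethyltrideca-3,11-diene-2,5-dione
Product: 18 (3E,6S,7R,8S,11E)-2,6-bis(TBSO)-13-(TBDPSO)-8-ethenyl-3,7,8,11-tetramethyltrideca-1,3,11-trien-5-one
Conditions: TBSOTf, Et3N, CH2Cl2, −78 → 0 °C
Reagents that add atoms: tert-butyldimethylsilyl trifluoromethanesulfonate CC(C)(C)[Si](C)(C)OS(=O)(=O)C(F)(F)F
Why: Soft enolisation (silyl triflate and amine) of the methyl ketone at its α'-methyl group should give the cross-conjugated 2-siloxydiene, while the C1 ketone has only the hindered, silyloxy-bearing C2–H and stays a ketone.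

Step 10
Reactants: 18 (3E,6S,7R,8S,11E)-2,6-bis(TBSO)-13-(TBDPSO)-8-ethenyl-3,7,8,11-tetramethyltrideca-1,3,11-trien-5-one
Product: 19 (2S,3R,4S)-2,7-bis(TBSO)-4-[(3E)-5-(TBDPSO)-3-methylpent-3-en-1-yl]-3,4,8-trimethyl-3,4,4a,5,6,8a-hexahydronaphthalen-1(2H)-one (mixture of C4a/C8a ring-fusion diastereomers)
Conditions: PhMe (0.01 M), BHT, Et3N (trace), sealed tube, 180 °C
Reagents that add atoms: none
Why: Thermal intramolecular Diels–Alder reaction: the (E)-2-silyloxy-1,3-diene C6=C7(OTBS)–C8(Me)=C8a adds across the vinyl group C4a=C5 in a concerted, asynchronous [4+2] cycloaddition in which the unhindered C5–C6 bond is advanced and the C4a–C8a bond follows. The closest known reaction type is the thermal cycloaddition of 2-silyloxy-deca-1,3,9-trienes that carry an unactivated terminal alkene, which gives a regiodefined cyclohexenyl silyl ether. Ring A is closed as the new cyclohexene (the [4+2] ring, holding the enol ether C7=C8), and ring B is closed in the same event as the six-membered ring of the four-atom tether C1–C4 in the fused mode, the tether leaving the E-diene terminus from the outside. The two new stereocentres C4a and C8a are set by the endo or exo placement of the tether (cis or trans fusion) and by a chair-like tether that keeps the C2 silyloxy group, the C3 methyl group and the C4 side chain equatorial; both are temporary and are planarised in step 11, so any mixture converges. The step therefore needs only periselectivity and regioselectivity: the short tether excludes the bridged mode and the remote trisubstituted alkene (which would need an eight-membered ring), the quaternary C4 favours ring closure, and the E geometry fixed in step 8 lets the diene reach its s-cis form. The regiodefined enol ether C7=C8 that results is the handle for the quaternary C8.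

Step 11
Reactants: 19 (2S,3R,4S)-2,7-bis(TBSO)-4-[(3E)-5-(TBDPSO)-3-methylpent-3-en-1-yl]-3,4,8-trimethyl-3,4,4a,5,6,8a-hexahydronaphthalen-1(2H)-one
Product: 22 (2S,3R,4R)-2,7-bis(TBSO)-4-[(3E)-5-(TBDPSO)-3-methylpent-3-en-1-yl]-3,4,8-trimethyl-3,4,5,6-tetrahydronaphthalen-1(2H)-one, via lithium dienolate 20 (not isolated), via sulfilimine adduct 21 (not isolated)
Conditions: LiN(i-Pr)2, THF, −78 °C; PhS(Cl)=N-t-Bu, −78 → 0 °C
Reagents that add atoms: none
Why: One-pot enolate dehydrogenation with a sulfinimidoyl chloride (α-sulfenylation then syn-elimination): the doubly activated C8a–H (α to the C1 ketone, allylic to the enol ether) is removed, the dienolate should be sulfenylated at C8a cis to the C4a hydrogen as ring-fusion enolates react, and the sulfilimine abstracts the only β-hydrogen (C4a–H) through a five-membered transition state, so both Diels–Alder stereocentres are erased and every isomer of 19 gives the same dienol ether.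

Step 12
Reactants: 22 (2S,3R,4R)-2,7-bis(TBSO)-4-[(3E)-5-(TBDPSO)-3-methylpent-3-en-1-yl]-3,4,8-trimethyl-3,4,5,6-tetrahydronaphthalen-1(2H)-one
Product: 23 (2S,3R,4R,8S)-2-(TBSO)-4-[(3E)-5-(TBDPSO)-3-methylpent-3-en-1-yl]-8-(hydroxymethyl)-3,4,8-trimethyl-3,4,5,6-tetrahydronaphthalene-1,7(2H,8H)-dione
Conditions: Sc(OTf)3 (10 mol %), chiral 6,6'-bis(1-hydroxy-2,2-dimethylpropyl)-2,2'-bipyridine (12 mol %, enantiomer chosen for 8S), aq. HCHO (5 equiv), DME–H2O (9:1), −20 °C
Reagents that add atoms: formaldehyde C=O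
Why: Catalytic asymmetric Mukaiyama aldol reaction with aqueous formaldehyde (hydroxymethylation of a silicon enolate by a chiral Sc(OTf)3–bipyridine complex): attack should occur at C8 (α) because C4a (γ) is fully substituted, neopentyl and is the β-carbon of the C1 enone, and the chiral complex selects the enol-ether face, so the quaternary C8 is set by catalyst control on an almost planar ring system in which C4 (axial methyl only) exerts little bias.

Step 13
Reactants: 23 (2S,3R,4R,8S)-2-(TBSO)-4-[(3E)-5-(TBDPSO)-3-methylpent-3-en-1-yl]-8-(hydroxymethyl)-3,4,8-trimethyl-3,4,5,6-tetrahydronaphthalene-1,7(2H,8H)-dione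
Product: 24 (2S,3R,4R,8S)-8-(acetoxymethyl)-2-(TBSO)-4-[(3E)-5-(TBDPSO)-3-methylpent-3-en-1-yl]-3,4,8-trimethyl-3,4,5,6-tetrahydronaphthalene-1,7(2H,8H)-dione
Conditions: Ac2O, pyridine, DMAP (cat.), CH2Cl2, 0 °C
Reagents that add atoms: acetic anhydride CC(=O)OC(C)=O
Why: O-Acylation of the neopentyl primary alcohol at 0 °C should outpace retro-aldol loss of formaldehyde, and no stereocentre is touched.

Step 14
Reactants: 24 (2S,3R,4R,8S)-8-(acetoxymethyl)-2-(TBSO)-4-[(3E)-5-(TBDPSO)-3-methylpent-3-en-1-yl]-3,4,8-trimethyl-3,4,5,6-tetrahydronaphthalene-1,7(2H,8H)-dione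
Product: 25 (2S,3R,4R,8S)-8-(acetoxymethyl)-2-hydroxy-4-[(3E)-5-hydroxy-3-methylpent-3-en-1-yl]-3,4,8-trimethyl-3,4,5,6-tetrahydronaphthalene-1,7(2H,8H)-dione
Conditions: HF·pyridine, pyridine, THF, 0 → 23 °C
Reagents that add atoms: none
Why: Fluoride-mediated cleavage of both silyl ethers under buffered HF·pyridine should leave the acetate, the β-acetoxy ketone (no hydrogen at C8, so no elimination) and the enone intact.

Step 15
Reactants: 25 (2S,3R,4R,8S)-8-(acetoxymethyl)-2-hydroxy-4-[(3E)-5-hydroxy-3-methylpent-3-en-1-yl]-3,4,8-trimethyl-3,4,5,6-tetrahydronaphthalene-1,7(2H,8H)-dione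
Product: 26 (4S,8S)-8-(acetoxymethyl)-2-hydroxy-4-[(3E)-5-hydroxy-3-methylpent-3-en-1-yl]-3,4,8-trimethyl-5,6-dihydronaphthalene-1,7(4H,8H)-dione (target)
Conditions: Cu(OAc)2 (2.2 equiv), MeOH, 23 °C
Reagents that add atoms: none
Why: Cu(OAc)2 oxidation of an α-ketol (through its enediol) is selective for the acyloin over the primary allylic alcohol and the acetate, and the resulting C1/C2 dione enolises toward C3 to the conjugated, hydrogen-bonded diosphenol, which removes the temporary centres C2 and C3 and leaves C4 and C8 untouched.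

**Compound list**

1 | hexa-1,5-diyne | C#CCCC#C | starting material
2 | (1E,5E)-1,6-bis(dimethylalumanyl)-2,5-dimethylhexa-1,5-diene | C[Al](C)/C=C(C)/CC/C(C)=C/[Al](C)C | intermediate
3 | (2E,6E)-3,6-dimethylocta-2,6-diene-1,8-diol | OC/C=C(C)/CC/C(C)=C/CO | intermediate
4 | (2E,6E)-8-(TBDPSO)-3,6-dimethylocta-2,6-dien-1-ol | OC/C=C(C)/CC/C(C)=C/CO[Si](c1ccccc1)(c2ccccc2)C(C)(C)C | intermediate
5 | propanoyl chloride | CCC(=O)Cl | starting material
6 | (2E,6E)-8-(TBDPSO)-3,6-dimethylocta-2,6-dien-1-yl propanoate | CCC(=O)OC/C=C(C)/CC/C(C)=C/CO[Si](c1ccccc1)(c2ccccc2)C(C)(C)C | intermediate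
7 | boron ketene acetal of 6 (methyl cis to O–B, (R,R)-diazaborolidine on oxygen) | C/C=C(\OB1N(S(=O)(=O)c2cc(C(F)(F)F)cc(C(F)(F)F)c2)[C@H](c3ccccc3)[C@@H](c4ccccc4)N1S(=O)(=O)c5cc(C(F)(F)F)cc(C(F)(F)F)c5)OC/C=C(C)/CC/C(C)=C/CO[Si](c6ccccc6)(c7ccccc7)C(C)(C)C | intermediate
8 | acyloxyborane of acid 9 with the (R,R)-diazaborolidine | O=C(OB1N(S(=O)(=O)c2cc(C(F)(F)F)cc(C(F)(F)F)c2)[C@H](c3ccccc3)[C@@H](c4ccccc4)N1S(=O)(=O)c5cc(C(F)(F)F)cc(C(F)(F)F)c5)[C@H](C)[C@@](C=C)(C)CC/C(C)=C/CO[Si](c6ccccc6)(c7ccccc7)C(C)(C)C | intermediate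
9 | (2R,3S,6E)-8-(TBDPSO)-3-ethenyl-2,3,6-trimethyloct-6-enoic acid | OC(=O)[C@H](C)[C@@](C=C)(C)CC/C(C)=C/CO[Si](c1ccccc1)(c2ccccc2)C(C)(C)C | intermediate
10 | (2R,3S,6E)-8-(TBDPSO)-3-ethenyl-2,3,6-trimethyloct-6-en-1-ol | OC[C@H](C)[C@@](C=C)(C)CC/C(C)=C/CO[Si](c1ccccc1)(c2ccccc2)C(C)(C)C | intermediate
11 | (2R,3S,6E)-8-(TBDPSO)-3-ethenyl-2,3,6-trimethyloct-6-enal | O=C[C@H](C)[C@@](C=C)(C)CC/C(C)=C/CO[Si](c1ccccc1)(c2ccccc2)C(C)(C)C | intermediate
12 | 2,3-dimethylfuran | Cc1occc1C | starting material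
13 | 5-lithio-2,3-dimethylfuran | Cc1oc([Li])cc1C | intermediate
14 | lithium (1S,2R,3S,6E)-8-(TBDPSO)-1-(4,5-dimethylfuran-2-yl)-3-ethenyl-2,3,6-trimethyloct-6-en-1-olate | Cc1oc(cc1C)[C@@H](O[Li])[C@H](C)[C@@](C=C)(C)CC/C(C)=C/CO[Si](c2ccccc2)(c3ccccc3)C(C)(C)C | intermediate
15 | 2-[(1S,2R,3S,6E)-1-(TBSO)-8-(TBDPSO)-3-ethenyl-2,3,6-trimethyloct-6-en-1-yl]-4,5-dimethylfuran | Cc1oc(cc1C)[C@@H](O[Si](C)(C)C(C)(C)C)[C@H](C)[C@@](C=C)(C)CC/C(C)=C/CO[Si](c2ccccc2)(c3ccccc3)C(C)(C)C | intermediate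
16 | (3Z,6S,7R,8S,11E)-6-(TBSO)-13-(TBDPSO)-8-ethenyl-3,7,8,11-tetramethyltrideca-3,11-diene-2,5-dione | CC(=O)/C(C)=C\C(=O)[C@@H](O[Si](C)(C)C(C)(C)C)[C@H](C)[C@@](C=C)(C)CC/C(C)=C/CO[Si](c1ccccc1)(c2ccccc2)C(C)(C)C | intermediate
17 | (3E,6S,7R,8S,11E)-6-(TBSO)-13-(TBDPSO)-8-ethenyl-3,7,8,11-tetramethyltrideca-3,11-diene-2,5-dione | CC(=O)/C(C)=C/C(=O)[C@@H](O[Si](C)(C)C(C)(C)C)[C@H](C)[C@@](C=C)(C)CC/C(C)=C/CO[Si](c1ccccc1)(c2ccccc2)C(C)(C)C | intermediate
18 | (3E,6S,7R,8S,11E)-2,6-bis(TBSO)-13-(TBDPSO)-8-ethenyl-3,7,8,11-tetramethyltrideca-1,3,11-trien-5-one | C=C(O[Si](C)(C)C(C)(C)C)/C(C)=C/C(=O)[C@@H](O[Si](C)(C)C(C)(C)C)[C@H](C)[C@@](C=C)(C)CC/C(C)=C/CO[Si](c1ccccc1)(c2ccccc2)C(C)(C)C | intermediate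
19 | (2S,3R,4S)-2,7-bis(TBSO)-4-[(3E)-5-(TBDPSO)-3-methylpent-3-en-1-yl]-3,4,8-trimethyl-3,4,4a,5,6,8a-hexahydronaphthalen-1(2H)-one, C4a/C8a mixture | CC1=C(O[Si](C)(C)C(C)(C)C)CCC2C1C(=O)[C@@H](O[Si](C)(C)C(C)(C)C)[C@H](C)[C@@]2(C)CC/C(C)=C/CO[Si](c3ccccc3)(c4ccccc4)C(C)(C)C | intermediate
20 | lithium C1=C8a dienolate of 19 (C4a mixture) | CC1=C(O[Si](C)(C)C(C)(C)C)CCC2C1=C(O[Li])[C@@H](O[Si](C)(C)C(C)(C)C)[C@H](C)[C@@]2(C)CC/C(C)=C/CO[Si](c3ccccc3)(c4ccccc4)C(C)(C)C | intermediate
21 | C8a-(N-tert-butyl-S-phenylsulfilimine) adduct of 19 (C4a/C8a mixture) | CC1=C(O[Si](C)(C)C(C)(C)C)CCC2C1(S(=NC(C)(C)C)c5ccccc5)C(=O)[C@@H](O[Si](C)(C)C(C)(C)C)[C@H](C)[C@@]2(C)CC/C(C)=C/CO[Si](c3ccccc3)(c4ccccc4)C(C)(C)C | intermediate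
22 | (2S,3R,4R)-2,7-bis(TBSO)-4-[(3E)-5-(TBDPSO)-3-methylpent-3-en-1-yl]-3,4,8-trimethyl-3,4,5,6-tetrahydronaphthalen-1(2H)-one | CC1=C(O[Si](C)(C)C(C)(C)C)CCC2=C1C(=O)[C@@H](O[Si](C)(C)C(C)(C)C)[C@H](C)[C@@]2(C)CC/C(C)=C/CO[Si](c3ccccc3)(c4ccccc4)C(C)(C)C | intermediate
23 | (2S,3R,4R,8S)-2-(TBSO)-4-[(3E)-5-(TBDPSO)-3-methylpent-3-en-1-yl]-8-(hydroxymethyl)-3,4,8-trimethyl-3,4,5,6-tetrahydronaphthalene-1,7(2H,8H)-dione | OC[C@@]1(C)C(=O)CCC2=C1C(=O)[C@@H](O[Si](C)(C)C(C)(C)C)[C@H](C)[C@@]2(C)CC/C(C)=C/CO[Si](c3ccccc3)(c4ccccc4)C(C)(C)C | intermediate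
24 | (2S,3R,4R,8S)-8-(acetoxymethyl)-2-(TBSO)-4-[(3E)-5-(TBDPSO)-3-methylpent-3-en-1-yl]-3,4,8-trimethyl-3,4,5,6-tetrahydronaphthalene-1,7(2H,8H)-dione | CC(=O)OC[C@@]1(C)C(=O)CCC2=C1C(=O)[C@@H](O[Si](C)(C)C(C)(C)C)[C@H](C)[C@@]2(C)CC/C(C)=C/CO[Si](c3ccccc3)(c4ccccc4)C(C)(C)C | intermediate
25 | (2S,3R,4R,8S)-8-(acetoxymethyl)-2-hydroxy-4-[(3E)-5-hydroxy-3-methylpent-3-en-1-yl]-3,4,8-trimethyl-3,4,5,6-tetrahydronaphthalene-1,7(2H,8H)-dione | CC(=O)OC[C@@]1(C)C(=O)CCC2=C1C(=O)[C@@H](O)[C@H](C)[C@@]2(C)CC/C(C)=C/CO | intermediate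
26 | (4S,8S)-8-(acetoxymethyl)-2-hydroxy-4-[(3E)-5-hydroxy-3-methylpent-3-en-1-yl]-3,4,8-trimethyl-5,6-dihydronaphthalene-1,7(4H,8H)-dione | CC(=O)OC[C@@]1(C)C(=O)CCC2=C1C(=O)C(O)=C(C)[C@@]2(C)CC/C(C)=C/CO | target

**Step count and risks**

Total steps: 15. Longest linear sequence: 15 steps (fully linear from hexa-1,5-diyne).

Steps most likely to fail:

1. Step 10. The unactivated vinyl group may add too slowly, so that thermal desilylation or polymerisation of the siloxydiene competes. The fallback sets out from 17 and returns at 22. Tsuji–Wacker oxidation of the vinyl group (PdCl2, CuCl, O2, DMF–H2O) should give the methyl ketone F1. Double soft enolisation (TBSOTf, Et3N) gives the bis(silyl enol ether) F2, whose electron-rich enol-ether dienophile is matched to the acyl-substituted diene. Heating gives the β-silyloxy ketone cycloadduct F3, and DBU removes the silanol from F3 by E1cB elimination to give 22 directly, which also makes step 11 unnecessary.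

2. Step 12. Facial discrimination by the catalyst on this dienol ether may be insufficient, or hydrolysis of the enol ether may compete. The fallback sets out from 22 and returns at 23 and 22. Non-selective hydroxymethylation (Yb(OTf)3, aq. HCHO, THF) gives 23 together with its C8 epimer, the hydroxymethyl ketone F5; the two are diastereomers and should separate by chromatography. F5 is recycled by retro-aldol loss of formaldehyde (K2CO3, MeOH) to the C8–H ketone F6, which is re-silylated (TBSOTf, Et3N) to 22.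

3. Step 11. Deprotonation may occur at C2 in place of C8a, or sulfenylation at the hindered ring-fusion carbon may be sluggish. The fallback sets out from 19 and returns at 22. Thermodynamic soft enolisation (TMSOTf, Et3N) gives the conjugated bis(silyloxy)diene F4, and Saegusa–Ito oxidation with Pd(OAc)2 in MeCN (β-hydride elimination from the palladium enolate toward C4a) gives 22.

**Further compounds**

F1 | step 10 | methyl ketone (17 with the C4 vinyl group oxidised to acetyl) | CC(=O)/C(C)=C/C(=O)[C@@H](O[Si](C)(C)C(C)(C)C)[C@H](C)[C@@](C(C)=O)(C)CC/C(C)=C/CO[Si](c1ccccc1)(c2ccccc2)C(C)(C)C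
F2 | step 10 | bis(silyl enol ether) (18 with the vinyl group replaced by 1-(TBSO)ethenyl) | C=C(O[Si](C)(C)C(C)(C)C)/C(C)=C/C(=O)[C@@H](O[Si](C)(C)C(C)(C)C)[C@H](C)[C@@](C(=C)O[Si](C)(C)C(C)(C)C)(C)CC/C(C)=C/CO[Si](c1ccccc1)(c2ccccc2)C(C)(C)C
F3 | step 10 | β-silyloxy ketone cycloadduct (19 bearing TBSO at C4a, C4a/C8a mixture) | CC1=C(O[Si](C)(C)C(C)(C)C)CCC2(O[Si](C)(C)C(C)(C)C)C1C(=O)[C@@H](O[Si](C)(C)C(C)(C)C)[C@H](C)[C@@]2(C)CC/C(C)=C/CO[Si](c3ccccc3)(c4ccccc4)C(C)(C)C
F4 | step 11 | bis(silyloxy)diene (C1 trimethylsilyl enol ether of 19, C1=C8a, C4a mixture) | CC1=C(O[Si](C)(C)C(C)(C)C)CCC2C1=C(O[Si](C)(C)C)[C@@H](O[Si](C)(C)C(C)(C)C)[C@H](C)[C@@]2(C)CC/C(C)=C/CO[Si](c3ccccc3)(c4ccccc4)C(C)(C)C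
F5 | step 12 | C8 epimer of hydroxymethyl ketone 23 (8R) | OC[C@]1(C)C(=O)CCC2=C1C(=O)[C@@H](O[Si](C)(C)C(C)(C)C)[C@H](C)[C@@]2(C)CC/C(C)=C/CO[Si](c3ccccc3)(c4ccccc4)C(C)(C)C
F6 | step 12 | C8–H ketone (23 without the hydroxymethyl group, C8 epimer mixture) | CC1C(=O)CCC2=C1C(=O)[C@@H](O[Si](C)(C)C(C)(C)C)[C@H](C)[C@@]2(C)CC/C(C)=C/CO[Si](c3ccccc3)(c4ccccc4)C(C)(C)C
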